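**Plan**
Retrosynthetic cuts, in order: the ring D enol ether C14=C15 (from a C15 methyl acetal), the C6–OAc bond (from the C6=C7 enol acetate), C6–C7 (ring B), O9–C13 and O–C15 (rings C and D), C11–C12, and C9–C10.
Forward: ring A (from β-cyclocitral) is joined to a C7–C8–C9–C11 hydroxy ester by an Ireland–Claisen rearrangement (C9–C10). The C12–C16 chain is added by radical allylation. Rings C and D close in one acid/gold cascade, ring B then closes by a 6-endo acyl radical cyclisation, C6 is acetoxylated, and the ring D enol ether is unveiled last.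
Enabling feature: the exocyclic C5=C6 methylene on ring A, left by the Claisen step. Its inner carbon C5 lies between the quaternary carbons C4 and C10 and is 1,3 to C9 across C10, so an acyl radical at C7 on the chain C10–C9–C8–C7 can only add 6-endo at C6.
Stereochemistry: C8 from an organocatalytic aldol. C9 and C10 from the Claisen step, steered by a temporary 1,3-dioxane ring (O9–C9–C8–C7–O7, removed in step 13) and a chair transition state. C13 from a Sharpless epoxidation opened with inversion. C5 in the ring B closure (axial methyls C19 and C20 block the β face). C6 by α-epoxidation of the enol acetate and an invertive 1,2-acyloxy shift.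

Key step: step 15

Remark: intermediates carry labdane numbering (C1–C20; O9 on C9, O7 on C7); 22–27 are carried as the mixture of C15 acetal epimers, which disappears in step 18, and the minor C9 epimer of 5–8 converges in step 5.

Step 1
Reactants: 1 β-cyclocitral
Product: 2 β-cyclogeraniol
Conditions: NaBH4, MeOH, 0 °C
Reagents that add atoms: none
Why: Borohydride 1,2-reduction of the hindered conjugated aldehyde (carbonyl reduction) should give the allylic alcohol; no stereocenter is formed.

Step 2
Reactants: 3 propanal; 4 ethyl glyoxylate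
Product: 6 ethyl (2R,3R)-2,4-dihydroxy-3-methylbutanoate, via aldol aldehyde 5 (not isolated)
Conditions: (S)-α,α-bis[3,5-bis(trifluoromethyl)phenyl]prolinol (10 mol%), MeCN/H2O, rt; then NaBH4, EtOH, 0 °C; used at once
Reagents that add atoms: none
Why: Enamine cross-aldol reaction (diarylprolinol organocatalysis) of propanal with the non-enolisable glyoxylate should set the methyl-bearing carbon (C8 of the target) by hydrogen-bond-directed attack on one face of the (E)-enamine, the anti carbinol center (C9) being of no consequence because it is erased in step 5, and borohydride then reduces only the aldehyde.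

Step 3
Reactants: 6 ethyl (2R,3R)-2,4-dihydroxy-3-methylbutanoate
Product: 7 ethyl (4R,5R)-2,2,5-trimethyl-1,3-dioxane-4-carboxylate
Conditions: 2-methoxypropene, PPTS (cat.), CH2Cl2, 0 °C
Reagents that add atoms: 2-methoxypropene, COC(C)=C
Why: Kinetic acetalisation of the 1,3-diol with the enol ether should outrun lactonisation and build the temporary 1,3-dioxane ring that joins O9 to O7; the stereocenters are untouched.

Step 4
Reactants: 7 ethyl (4R,5R)-2,2,5-trimethyl-1,3-dioxane-4-carboxylate; 2 β-cyclogeraniol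
Product: 8 (2,6,6-trimethylcyclohex-1-en-1-yl)methyl (4R,5R)-2,2,5-trimethyl-1,3-dioxane-4-carboxylate
Conditions: ClBu2SnOSnBu2Cl (5 mol%), toluene, reflux, 4 Å molecular sieves
Reagents that add atoms: none
Why: Distannoxane-catalysed transesterification under neutral conditions should exchange ethanol for the allylic alcohol without touching the acetonide or C8.

Step 5
Reactants: 8 (2,6,6-trimethylcyclohex-1-en-1-yl)methyl (4R,5R)-2,2,5-trimethyl-1,3-dioxane-4-carboxylate
Product: 11 (4R,5R)-2,2,5-trimethyl-4-[(1S)-1,3,3-trimethyl-2-methylidenecyclohexyl]-1,3-dioxane-4-carboxylic acid, via silyl ketene acetal 9 (not isolated), via trimethylsilyl ester 10 (not isolated)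
Conditions: LiN(iPr)2, THF, −78 °C; Me3SiCl/Et3N; −78 → 65 °C; aqueous work-up
Reagents that add atoms: none
Why: Ireland–Claisen rearrangement: lithium chelation between the enolate oxygen and ring oxygen O9 fixes the ketene acetal geometry, the allyl terminus C10 should attack the exocyclic carbon C9 on the face anti to the C8 methyl of the temporary dioxane ring, and the chair transition state (C8 and C20 pseudo-axial, O9 pseudo-equatorial) relates C9 to C10, so both quaternary centers are set, the C9 epimers of 8 converge, and the exocyclic C5=C6 bond is left behind.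

Step 6
Reactants: 11 (4R,5R)-2,2,5-trimethyl-4-[(1S)-1,3,3-trimethyl-2-methylidenecyclohexyl]-1,3-dioxane-4-carboxylic acid
Product: 12 [(4R,5R)-2,2,5-trimethyl-4-[(1S)-1,3,3-trimethyl-2-methylidenecyclohexyl]-1,3-dioxan-4-yl]methanol
Conditions: LiAlH4, THF, 0 °C → reflux
Reagents that add atoms: none
Why: Hydride reduction of the carboxylic acid should give the neopentyl alcohol (C11); acetonide and alkene are inert.

Step 7
Reactants: 12 [(4R,5R)-2,2,5-trimethyl-4-[(1S)-1,3,3-trimethyl-2-methylidenecyclohexyl]-1,3-dioxan-4-yl]methanol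
Product: 13 (4R,5R)-4-(iodomethyl)-2,2,5-trimethyl-4-[(1S)-1,3,3-trimethyl-2-methylidenecyclohexyl]-1,3-dioxane
Conditions: I2, PPh3, imidazole, toluene, 80 °C
Reagents that add atoms: iodine, [I][I]
Why: Appel-type iodination should replace the primary hydroxyl by SN2 displacement of the oxyphosphonium group at C11; no stereocenter is involved.

Step 8
Reactants: 14 methallyl alcohol (2-methylprop-2-en-1-ol)
Product: 15 2-[(tributylstannyl)methyl]prop-2-en-1-ol
Conditions: nBuLi (2.2 equiv), TMEDA, Et2O, 0 °C → rt; Bu3SnCl, −78 °C → rt; aqueous work-up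
Reagents that add atoms: tributyltin chloride, CCCC[Sn](Cl)(CCCC)CCCC
Why: Double deprotonation gives the allylic dianion, which should be stannylated at carbon (allylic metalation–stannylation).

Step 9
Reactants: 13 (4R,5R)-4-(iodomethyl)-2,2,5-trimethyl-4-[(1S)-1,3,3-trimethyl-2-methylidenecyclohexyl]-1,3-dioxane; 15 2-[(tributylstannyl)methyl]prop-2-en-1-ol
Product: 16 2-methylidene-4-[(4R,5R)-2,2,5-trimethyl-4-[(1S)-1,3,3-trimethyl-2-methylidenecyclohexyl]-1,3-dioxan-4-yl]butan-1-ol
Conditions: AIBN (cat.), benzene, 80 °C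
Reagents that add atoms: none
Why: Keck radical allylation (addition–fragmentation chain) should form C11–C12 at a neopentyl center where SN2 chemistry would fail; closure of the C11 radical onto C5=C6 would be 5-endo or 4-exo and should not compete.

Step 10
Reactants: 16 2-methylidene-4-[(4R,5R)-2,2,5-trimethyl-4-[(1S)-1,3,3-trimethyl-2-methylidenecyclohexyl]-1,3-dioxan-4-yl]butan-1-ol
Product: 17 [(2S)-2-{2-[(4R,5R)-2,2,5-trimethyl-4-[(1S)-1,3,3-trimethyl-2-methylidenecyclohexyl]-1,3-dioxan-4-yl]ethyl}oxiran-2-yl]methanol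
Conditions: Ti(OiPr)4 (10 mol%), diethyl L-(+)-tartrate (12 mol%), tBuOOH, 4 Å molecular sieves, CH2Cl2, −20 °C
Reagents that add atoms: tert-butyl hydroperoxide, CC(C)(C)OO
Why: Sharpless asymmetric epoxidation of the 2-substituted allylic alcohol should set C13 under reagent control (the L-tartrate directs oxygen to one face of C13=C16), while the non-allylic C5=C6 bond is inert to the titanium peroxide.

Step 11
Reactants: 17 [(2S)-2-{2-[(4R,5R)-2,2,5-trimethyl-4-[(1S)-1,3,3-trimethyl-2-methylidenecyclohexyl]-1,3-dioxan-4-yl]ethyl}oxiran-2-yl]methanol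
Product: 18 (2R)-2-{2-[(4R,5R)-2,2,5-trimethyl-4-[(1S)-1,3,3-trimethyl-2-methylidenecyclohexyl]-1,3-dioxan-4-yl]ethyl}oxirane-2-carbaldehyde
Conditions: Dess–Martin periodinane, NaHCO3, CH2Cl2, 0 °C → rt
Reagents that add atoms: none
Why: Dess–Martin oxidation of the primary alcohol under buffered conditions; the α-carbon is quaternary, so no epimerisation is possible.

Step 12
Reactants: 18 (2R)-2-{2-[(4R,5R)-2,2,5-trimethyl-4-[(1S)-1,3,3-trimethyl-2-methylidenecyclohexyl]-1,3-dioxan-4-yl]ethyl}oxirane-2-carbaldehyde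
Product: 19 (4R,5R)-4-{2-[(2S)-2-ethynyloxiran-2-yl]ethyl}-2,2,5-trimethyl-4-[(1S)-1,3,3-trimethyl-2-methylidenecyclohexyl]-1,3-dioxane
Conditions: dimethyl (1-diazo-2-oxopropyl)phosphonate, K2CO3, MeOH, 0 °C → rt
Reagents that add atoms: dimethyl (1-diazo-2-oxopropyl)phosphonate, COP(=O)(OC)C(=[N+]=[N-])C(C)=O
Why: Seyferth–Gilbert homologation with the Ohira–Bestmann reagent should convert the aldehyde into the terminal alkyne C14≡C15 under mild carbonate conditions that leave the epoxide intact.

Step 13
Reactants: 19 (4R,5R)-4-{2-[(2S)-2-ethynyloxiran-2-yl]ethyl}-2,2,5-trimethyl-4-[(1S)-1,3,3-trimethyl-2-methylidenecyclohexyl]-1,3-dioxane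
Product: 22 (13R)-15ξ-methoxy-9α,13:15,16-diepoxy-6,7-secolabd-5(6)-en-7-ol, via diol alkyne 20 (not isolated), via dihydrofuran alcohol 21 (not isolated)
Conditions: camphorsulfonic acid (10 mol%), CH2Cl2/MeOH (10:1), 0 °C → rt; then Ph3PAuCl (2 mol%), AgBF4 (2 mol%), MeOH, rt
Reagents that add atoms: methanol, CO
Why: Acid-promoted 5-exo opening of the tertiary propargylic epoxide by O9 with inversion at C13 should close ring C while methanol removes the isopropylidene group, after which gold-catalysed 5-endo-dig cycloisomerisation of the new homopropargylic alcohol and acid-catalysed addition of methanol to the enol ether close ring D as its methyl acetal, so that the C7 hydroxyl is the only free alcohol left.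

Step 14
Reactants: 22 (13R)-15ξ-methoxy-9α,13:15,16-diepoxy-6,7-secolabd-5(6)-en-7-ol
Product: 23 (13R)-15ξ-methoxy-9α,13:15,16-diepoxy-6,7-secolabd-5(6)-en-7-al
Conditions: Dess–Martin periodinane, NaHCO3, CH2Cl2, 0 °C
Reagents that add atoms: none
Why: Dess–Martin oxidation of the primary alcohol; buffered neutral conditions should avoid epimerisation at C8 and β-elimination of the C9 ether.

Step 15
Reactants: 23 (13R)-15ξ-methoxy-9α,13:15,16-diepoxy-6,7-secolabd-5(6)-en-7-al
Product: 24 (13R)-15ξ-methoxy-9α,13:15,16-diepoxy-5α-labdan-7-one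
Conditions: tert-dodecanethiol (20 mol%), di-tert-butyl hyponitrite (5 mol%, two portions), 1,4-dioxane (0.02 M), 60 °C
Reagents that add atoms: none
Why: The thiyl radical abstracts the aldehydic hydrogen of 23 (polarity-reversal catalysis), the nucleophilic acyl radical at C7 adds to the unsubstituted terminus C6 of the exocyclic C5=C6 bond, and the tertiary C5 radical takes hydrogen back from the thiol, so the chain needs no stoichiometric reagent; the closest known reaction types are the thiol-catalysed radical-chain cyclisation of unsaturated aldehydes and the 6-endo acyl radical cyclisation of selenoesters onto 1,1-disubstituted alkenes. Ring B closes in the 6-endo-trig mode through a chair-like transition state in which the C8 methyl is already equatorial and the C9–O bond axial. The new stereocenter C5 is set in the hydrogen transfer: the axial methyl groups C19 on C4 and C20 on C10 block the β face, so hydrogen should arrive from the α face and give the trans ring fusion. The step needs 6-endo over 5-exo regioselectivity and must outrun decarbonylation of the α-branched acyl radical: 5-exo attack would have to build a quaternary C5 between the quaternary C4 and C10 and would leave a primary radical, the 1,3-relation of C5 and C9 across C10 holds the acyl radical next to C6, and the low temperature of the hyponitrite initiator keeps loss of CO slow. C8 is not touched, and the acetal and the ether rings should be inert to the thiyl chain at 60 °C.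

Step 16
Reactants: 24 (13R)-15ξ-methoxy-9α,13:15,16-diepoxy-5α-labdan-7-one
Product: 25 (13R)-15ξ-methoxy-9α,13:15,16-diepoxylabd-6-en-7-yl acetate
Conditions: LiN(iPr)2, THF, −78 °C; Ac2O, −78 → 0 °C
Reagents that add atoms: acetic anhydride, CC(=O)OC(C)=O
Why: Kinetic deprotonation at the methylene C6 in preference to the methine C8 (whose deprotonation would also expel the C9 ether) and O-acetylation of the lithium enolate should give the Δ6 enol acetate regioselectively.

Step 17
Reactants: 25 (13R)-15ξ-methoxy-9α,13:15,16-diepoxylabd-6-en-7-yl acetate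
Product: 27 (13R)-6β-acetoxy-15ξ-methoxy-9α,13:15,16-diepoxylabdan-7-one, via enol ester epoxide 26 (not isolated)
Conditions: dimethyldioxirane (acetone), CH2Cl2, −20 °C; evaporate; toluene, 110 °C
Reagents that add atoms: dimethyldioxirane, CC1(C)OO1
Why: Epoxidation of the enol acetate should occur from the α face (the β face of C6 is screened by the axial methyls C19 and C20), and the thermal concerted 1,2-acyloxy shift of the enol ester epoxide, which proceeds with inversion at C6, should then give the axial 6β-acetate and the C7 ketone without acid or base.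

Step 18
Reactants: 27 (13R)-6β-acetoxy-15ξ-methoxy-9α,13:15,16-diepoxylabdan-7-one
Product: 28 (13R)-6β-acetoxy-9α,13:15,16-diepoxylabd-14-en-7-one (target)
Conditions: Me3SiOTf (1.2 equiv), iPr2NEt (2 equiv), CH2Cl2, −78 → −20 °C; NaHCO3 quench
Reagents that add atoms: none
Why: Silyl-triflate-mediated acetal-to-enol-ether elimination: ionisation of the C15 acetal to the ring D oxocarbenium ion and removal of a proton from C14 (the only adjacent carbon with hydrogen) by the hindered amine should unveil the acid-labile 2,3-dihydrofuran in a buffered medium at low temperature.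

**Compound list**
1 | β-cyclocitral (2,6,6-trimethylcyclohex-1-ene-1-carbaldehyde) | CC1=C(C=O)C(C)(C)CCC1 | starting material
2 | β-cyclogeraniol ((2,6,6-trimethylcyclohex-1-en-1-yl)methanol) | CC1=C(CO)C(C)(C)CCC1 | intermediate
3 | propanal | CCC=O | starting material
4 | ethyl glyoxylate | CCOC(=O)C=O | starting material
5 | ethyl (2R,3S)-2-hydroxy-3-methyl-4-oxobutanoate | CCOC(=O)[C@H](O)[C@H](C)C=O | intermediate
6 | ethyl (2R,3R)-2,4-dihydroxy-3-methylbutanoate | CCOC(=O)[C@H](O)[C@H](C)CO | intermediate
7 | ethyl (4R,5R)-2,2,5-trimethyl-1,3-dioxane-4-carboxylate | CCOC(=O)[C@@H]1OC(C)(C)OC[C@H]1C | intermediate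
8 | (2,6,6-trimethylcyclohex-1-en-1-yl)methyl (4R,5R)-2,2,5-trimethyl-1,3-dioxane-4-carboxylate | CC1=C(COC(=O)[C@@H]2OC(C)(C)OC[C@H]2C)C(C)(C)CCC1 | intermediate
9 | (4Z,5R)-2,2,5-trimethyl-4-{[(2,6,6-trimethylcyclohex-1-en-1-yl)methoxy](trimethylsilyloxy)methylidene}-1,3-dioxane | C[C@@H]1COC(C)(C)O/C1=C(\O[Si](C)(C)C)OCC1=C(C)CCCC1(C)C | intermediate
10 | trimethylsilyl (4R,5R)-2,2,5-trimethyl-4-[(1S)-1,3,3-trimethyl-2-methylidenecyclohexyl]-1,3-dioxane-4-carboxylate | C[Si](C)(C)OC(=O)[C@]1(OC(C)(C)OC[C@H]1C)[C@@]1(C)CCCC(C)(C)C1=C | intermediate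
11 | (4R,5R)-2,2,5-trimethyl-4-[(1S)-1,3,3-trimethyl-2-methylidenecyclohexyl]-1,3-dioxane-4-carboxylic acid | OC(=O)[C@]1(OC(C)(C)OC[C@H]1C)[C@@]1(C)CCCC(C)(C)C1=C | intermediate
12 | [(4R,5R)-2,2,5-trimethyl-4-[(1S)-1,3,3-trimethyl-2-methylidenecyclohexyl]-1,3-dioxan-4-yl]methanol | OC[C@]1(OC(C)(C)OC[C@H]1C)[C@@]1(C)CCCC(C)(C)C1=C | intermediate
13 | (4R,5R)-4-(iodomethyl)-2,2,5-trimethyl-4-[(1S)-1,3,3-trimethyl-2-methylidenecyclohexyl]-1,3-dioxane | IC[C@]1(OC(C)(C)OC[C@H]1C)[C@@]1(C)CCCC(C)(C)C1=C | intermediate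
14 | methallyl alcohol (2-methylprop-2-en-1-ol) | CC(=C)CO | starting material
15 | 2-[(tributylstannyl)methyl]prop-2-en-1-ol | OCC(=C)C[Sn](CCCC)(CCCC)CCCC | intermediate
16 | 2-methylidene-4-[(4R,5R)-2,2,5-trimethyl-4-[(1S)-1,3,3-trimethyl-2-methylidenecyclohexyl]-1,3-dioxan-4-yl]butan-1-ol | OCC(=C)CC[C@]1(OC(C)(C)OC[C@H]1C)[C@@]1(C)CCCC(C)(C)C1=C | intermediate
17 | [(2S)-2-{2-[(4R,5R)-2,2,5-trimethyl-4-[(1S)-1,3,3-trimethyl-2-methylidenecyclohexyl]-1,3-dioxan-4-yl]ethyl}oxiran-2-yl]methanol | OC[C@]1(CO1)CC[C@]1(OC(C)(C)OC[C@H]1C)[C@@]1(C)CCCC(C)(C)C1=C | intermediate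
18 | (2R)-2-{2-[(4R,5R)-2,2,5-trimethyl-4-[(1S)-1,3,3-trimethyl-2-methylidenecyclohexyl]-1,3-dioxan-4-yl]ethyl}oxirane-2-carbaldehyde | O=C[C@]1(CO1)CC[C@]1(OC(C)(C)OC[C@H]1C)[C@@]1(C)CCCC(C)(C)C1=C | intermediate
19 | (4R,5R)-4-{2-[(2S)-2-ethynyloxiran-2-yl]ethyl}-2,2,5-trimethyl-4-[(1S)-1,3,3-trimethyl-2-methylidenecyclohexyl]-1,3-dioxane | C#C[C@]1(CO1)CC[C@]1(OC(C)(C)OC[C@H]1C)[C@@]1(C)CCCC(C)(C)C1=C | intermediate
20 | (2R)-2-[(2R,5R)-5-ethynyl-5-(hydroxymethyl)-2-[(1S)-1,3,3-trimethyl-2-methylidenecyclohexyl]oxolan-2-yl]propan-1-ol | OC[C@@H](C)[C@]1(CC[C@](CO)(C#C)O1)[C@@]1(C)CCCC(C)(C)C1=C | intermediate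
21 | (13R)-9α,13:15,16-diepoxy-6,7-secolabda-5(6),14-dien-7-ol | OC[C@@H](C)[C@]1(CC[C@]2(C=COC2)O1)[C@@]1(C)CCCC(C)(C)C1=C | intermediate
22 | (13R)-15ξ-methoxy-9α,13:15,16-diepoxy-6,7-secolabd-5(6)-en-7-ol | OC[C@@H](C)[C@]1(CC[C@]2(CC(OC)OC2)O1)[C@@]1(C)CCCC(C)(C)C1=C | intermediate
23 | (13R)-15ξ-methoxy-9α,13:15,16-diepoxy-6,7-secolabd-5(6)-en-7-al | O=C[C@@H](C)[C@]1(CC[C@]2(CC(OC)OC2)O1)[C@@]1(C)CCCC(C)(C)C1=C | intermediate
24 | (13R)-15ξ-methoxy-9α,13:15,16-diepoxy-5α-labdan-7-one (8β-H, 8α-methyl) | C1C(=O)[C@@H](C)[C@]2(CC[C@]3(CC(OC)OC3)O2)[C@@]2(C)CCCC(C)(C)[C@H]12 | intermediate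
25 | (13R)-15ξ-methoxy-9α,13:15,16-diepoxylabd-6-en-7-yl acetate | C1=C(OC(C)=O)[C@@H](C)[C@]2(CC[C@]3(CC(OC)OC3)O2)[C@@]2(C)CCCC(C)(C)[C@H]12 | intermediate
26 | (13R)-6α,7α:9α,13:15,16-triepoxy-15ξ-methoxylabdan-7β-yl acetate | O1[C@H]2[C@]1(OC(C)=O)[C@@H](C)[C@]3(CC[C@]4(CC(OC)OC4)O3)[C@@]3(C)CCCC(C)(C)[C@H]23 | intermediate
27 | (13R)-6β-acetoxy-15ξ-methoxy-9α,13:15,16-diepoxylabdan-7-one | CC(=O)O[C@@H]1C(=O)[C@@H](C)[C@]2(CC[C@]3(CC(OC)OC3)O2)[C@@]2(C)CCCC(C)(C)[C@H]12 | intermediate
28 | (5S,6S,8S,9R,10S,13R)-6-acetoxy-9,13:15,16-diepoxylabd-14-en-7-one | CC(=O)O[C@@H]1C(=O)[C@@H](C)[C@]2(CC[C@]3(C=COC3)O2)[C@@]2(C)CCCC(C)(C)[C@H]12 | target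

Total step count: 18.
Longest linear sequence: 16 steps (3 and 4 to 28 through steps 2–7 and 9–18; steps 1 and 8 make the side inputs 2 and 15).

**Steps most likely to fail**

Step 5. The rearrangement may show poor facial discrimination at C9 (the axial acetonide methyl competes with the C8 methyl), or it may pass through a boat as well as a chair, which would erode the C9/C10 relationship. The fallback sets out from 8 and comes back at 11. It moves stereocontrol from the substrate to the reagent: 8 is converted with a chiral 2-bromo-4,5-diphenyl-1,3-bis(4-methylphenylsulfonyl)-1,3,2-diazaborolidine (enantiomer chosen to match the dioxane bias) and iPr2NEt in CH2Cl2 at −78 °C into the boron ketene acetal. This rearranges at −20 °C through a controller-enforced chair, and hydrolytic work-up should give 11. No compound outside the list arises (F0).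

Step 15. Loss of carbon monoxide from the α-branched acyl radical, or irreversible thiol addition to the exocyclic alkene, may outrun ring closure. The fallback sets out from 22 and comes back at 24. The acyl radical is made by selenium abstraction instead of hydrogen abstraction from the aldehyde, with a stoichiometric silane as hydrogen donor at room temperature. Alcohol 22 is oxidised with TEMPO (cat.)/PhI(OAc)2 in MeCN–H2O to (13R)-15ξ-methoxy-9α,13:15,16-diepoxy-6,7-secolabd-5(6)-en-7-oic acid F1. Treatment with (PhSe)2 and PBu3 in CH2Cl2 gives the Se-phenyl selenoester F2. (Me3Si)3SiH with Et3B/air in benzene at rt should then effect the same 6-endo closure to 24.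

Step 18. The silyl triflate may enolise and silylate the C7 ketone (toward C8 this would expel the C9 ether), or the new enol ether may ionise at C13 under Lewis acid and aromatise to the furan. The fallback sets out from 27 and comes back at 28. The acetal is first hydrolysed under conditions the product never sees: AcOH/THF/H2O at 40 °C gives the lactol (13R)-6β-acetoxy-15ξ-hydroxy-9α,13:15,16-diepoxylabdan-7-one F3. F3 is then dehydrated under basic conditions with MsCl and Et3N in CH2Cl2 (−40 °C → rt) by way of the anomeric mesylate, which should give 28.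

**Further compounds**
F0 | step 5 | none | none
F1 | step 15 | (13R)-15ξ-methoxy-9α,13:15,16-diepoxy-6,7-secolabd-5(6)-en-7-oic acid | OC(=O)[C@@H](C)[C@]1(CC[C@]2(CC(OC)OC2)O1)[C@@]1(C)CCCC(C)(C)C1=C
F2 | step 15 | Se-phenyl (13R)-15ξ-methoxy-9α,13:15,16-diepoxy-6,7-secolabd-5(6)-ene-7-selenoate | O=C([Se]c1ccccc1)[C@@H](C)[C@]1(CC[C@]2(CC(OC)OC2)O1)[C@@]1(C)CCCC(C)(C)C1=C
F3 | step 18 | (13R)-6β-acetoxy-15ξ-hydroxy-9α,13:15,16-diepoxylabdan-7-one | CC(=O)O[C@@H]1C(=O)[C@@H](C)[C@]2(CC[C@]3(CC(O)OC3)O2)[C@@]2(C)CCCC(C)(C)[C@H]12
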